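A direct plan would take the central ring as a preformed quinone: 2,5-bis(benzyloxy)-3,6-dibromo-1,4-benzoquinone A1 would be arylated twice by Suzuki–Miyaura coupling to terphenylquinone A2, A2 reduced to hydroquinone A3, the two para hydroxyls esterified one after the other (monoester A4, mixed diester A5), and all benzyl groups removed by hydrogenolysis.
Its weakest steps would be:
- The single esterification of centrosymmetric A3 (or of A2 through a redox relay): the two hydroxyls are equivalent, so the step would be statistical or would rest on an untested catalytic method on a quinone with four ortho substituents, late in the route.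
- The double Suzuki–Miyaura coupling on A1: a quinone would sit in a zerovalent palladium cycle as an oxidant, and its benzyloxy vinylogous esters would be exposed to aqueous base.
- The symmetry logic as a whole: a symmetric core would be built and its symmetry then broken, with the air-sensitive hydroquinone A3 handled in between.

**Retrosynthetic overview**
Central ring numbering: C1 carries the (S)-3-hydroxybutanoate oxygen, C2 OH, C3 aryl, C4 the 3-phenylpropanoate oxygen, C5 OH, C6 aryl.
The central ring is made last, by thermal ring expansion of a squarate-derived 4-acyloxy-4-alkenylcyclobutenone: C1–C4 are the four carbons of squaric acid, C5 and C6 the two alkyne carbons of an arylacetylene.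
Bond C1–C6 is formed by carbonyl addition of a vinyllithium; bond C4–C5 by 6π electrocyclisation of the dienylketene that arises when the four-membered ring opens. Both outer rings are bought.
In the cyclobutenone the four oxygens are already three different things (carbinol ester on C1, ketone on C4, benzyl enol ethers on C2 and C5), so the mixed 1,4-diester needs no mono-functionalisation of a symmetric core, no quinone in a palladium cycle and no free hydroquinone.
The (S) centre is bought as (S)-3-hydroxybutanoic acid.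

Key step: step 6

Remark: the tetrabenzyl core is C2-symmetric, so either para oxygen may receive either acyl group; the chiral one is placed first, and compounds 1, 2, 4, 8, 12 and 21 are taken as purchased.

Step 1
Reactants: 1 squaric acid; 2 benzyl alcohol
Product: 3 dibenzyl squarate (3,4-bis(benzyloxy)cyclobut-3-ene-1,2-dione)
Conditions: BnOH (3 equiv), toluene, reflux, Dean–Stark trap; crystallise
Reagents that add atoms: benzyl alcohol (2), OCc1ccccc1
Why: Squaric acid is a strong vinylogous acid and should be esterified by a primary alcohol under azeotropic removal of water (Fischer-type esterification without added catalyst), giving a squarate whose benzyl groups fall in the final hydrogenolysis.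

Step 2
Reactants: 3 dibenzyl squarate; 4 1-(benzyloxy)-4-bromobenzene
Product: 7 3-(benzyloxy)-4-[4-(benzyloxy)phenyl]cyclobut-3-ene-1,2-dione, via aryllithium 5 (not isolated), via squarate adduct 6 (not isolated)
Conditions: 4, n-BuLi (1.05 equiv), THF, −78 °C; add to 3 in THF, −78 °C; 2 M HCl quench; then 12 M HCl (cat.), CH2Cl2, rt
Reagents that add atoms: 1-(benzyloxy)-4-bromobenzene (4), Brc1ccc(OCc2ccccc2)cc1
Why: Bromine–lithium exchange, 1,2-addition of the aryllithium to one squarate carbonyl and acid-promoted loss of benzyl alcohol with allylic transposition of the carbonyl is the standard entry to 3-alkoxy-4-arylcyclobutenediones and places the first outer ring on the future C3.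

Step 3
Reactants: 8 1-(benzyloxy)-4-ethynylbenzene; 2 benzyl alcohol
Product: 9 1-(benzyloxy)-4-[2-(benzyloxy)ethenyl]benzene (E/Z mixture)
Conditions: BnOH (1.5 equiv), CsOH·H2O (20 mol%), NMP, rt to 60 °C
Reagents that add atoms: benzyl alcohol (2), OCc1ccccc1
Why: Base-catalysed anti-Markovnikov hydroalkoxylation of an arylacetylene, in which the alkoxide adds to the terminal carbon because the resulting vinyl anion carries the aryl group, should give the enol ether, whose geometry is erased in the next step.

Step 4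
Reactants: 9 1-(benzyloxy)-4-[2-(benzyloxy)ethenyl]benzene
Product: 11 1-(benzyloxy)-4-[(Z)-2-(benzyloxy)-1-bromoethenyl]benzene, via dibromide 10 (not isolated)
Conditions: Br2 (1.0 equiv), CH2Cl2, −78 °C; then i-Pr2NEt (2.5 equiv), −78 °C to rt; chromatography on Et3N-treated silica
Reagents that add atoms: bromine, BrBr
Why: Bromine addition to the enol ether and amine-induced dehydrobromination (loss of the bromide alpha to oxygen and of the benzylic proton) is the classical route to beta-bromo enol ethers and should favour the (Z)-bromide, in which the aryl group is trans to the benzyloxy group.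

Step 5
Reactants: 12 (S)-3-hydroxybutanoic acid
Product: 13 tert-butyldimethylsilyl (S)-3-[(tert-butyldimethylsilyl)oxy]butanoate
Conditions: t-BuMe2SiCl (2.2 equiv), imidazole (4.5 equiv), DMF, rt; pentane extraction
Reagents that add atoms: tert-butyldimethylsilyl chloride, CC(C)(C)[Si](C)(C)Cl
Why: Imidazole-mediated silylation of carbinol and carboxylic acid breaks no bond at C3, so the purchased (S) centre is carried through, and the silyl ester is a neutral precursor of the acid chloride.

Step 6
Reactants: 7 3-(benzyloxy)-4-[4-(benzyloxy)phenyl]cyclobut-3-ene-1,2-dione; 11 1-(benzyloxy)-4-[(Z)-2-(benzyloxy)-1-bromoethenyl]benzene; 13 tert-butyldimethylsilyl (S)-3-[(tert-butyldimethylsilyl)oxy]butanoate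
Product: 20 2,5-bis(benzyloxy)-3,6-bis[4-(benzyloxy)phenyl]-4-hydroxyphenyl (S)-3-[(tert-butyldimethylsilyl)oxy]butanoate, via acid chloride 14 (not isolated), via vinyllithium 15 (not isolated), via lithium alkoxide 16 (not isolated), via cyclobutenyl ester 17 (not isolated), via dienylketene 18 (not isolated), via cyclohexadienone 19 (not isolated)
Conditions: 13 (1.5 equiv), (COCl)2 (1.5 equiv), DMF (cat.), CH2Cl2, 0 °C to rt, evaporate (gives 14); 11 (1.15 equiv), t-BuLi (2.3 equiv), THF, −78 °C; add 7 (1.0 equiv), −78 °C; add 14, −78 to −20 °C; NaHCO3 work-up, basic alumina plug; then toluene (0.02 M), 2,6-lutidine (5 mol%), 110 °C, Ar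
Reagents that add atoms: 1-(benzyloxy)-4-[(Z)-2-(benzyloxy)-1-bromoethenyl]benzene (11), Br/C(c1ccc(OCc2ccccc2)cc1)=C\OCc1ccccc1; tert-butyldimethylsilyl (S)-3-[(tert-butyldimethylsilyl)oxy]butanoate (13), C[C@H](O[Si](C)(C)C(C)(C)C)CC(=O)O[Si](C)(C)C(C)(C)C
Why: Bromine–lithium exchange with retention gives vinyllithium 15 (lithium cis to the benzyloxy group, hence chelated and not set up for anti elimination), which adds to the ketone-like carbonyl of 7 next to the benzyloxy-bearing carbon (the other carbonyl is a deactivated vinylogous ester); acylation of alkoxide 16 by 14 gives ester 17, and on heating 17 should undergo conrotatory 4π electrocyclic opening of the four-membered ring to dienylketene 18, 6π electrocyclic closure to dienone 19 and enolisation to phenol 20. The closest known reaction type is the thermal ring expansion of squarate-derived 4-alkenyl-4-oxycyclobutenones to hydroquinone derivatives (Moore rearrangement), here with an acyl group on the carbinol oxygen in place of hydrogen, alkyl or silyl. The central benzene ring closes by a thermal disrotatory 6π electrocyclisation that forms the C4–C5 bond (the C1–C6 bond comes from the carbonyl addition), and tautomerisation to the arene makes the closure irreversible. No stereocentre is created: the carbinol carbon of 17 (formed as two diastereomers) becomes sp2, and the (S) centre lies in the acyl chain, away from every bond made or broken. The step needs outward rotation of the acyloxy group during ring opening, so that the alkenyl arm turns toward the ketene, which the lone-pair donor oxygen on that carbon should secure, and it needs the tertiary ester to survive, which the absence of beta hydrogens and the buffered non-polar medium favour. The result is a hydroquinone in which one para oxygen (the former carbinol oxygen, on C1) is acylated and the other (the former ketone oxygen, on C4) is free, without any statistical step.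

Step 7
Reactants: 20 2,5-bis(benzyloxy)-3,6-bis[4-(benzyloxy)phenyl]-4-hydroxyphenyl (S)-3-[(tert-butyldimethylsilyl)oxy]butanoate; 21 3-phenylpropanoyl chloride
Product: 22 2,5-bis(benzyloxy)-3,6-bis[4-(benzyloxy)phenyl]-4-[(3-phenylpropanoyl)oxy]phenyl (S)-3-[(tert-butyldimethylsilyl)oxy]butanoate
Conditions: 21 (1.3 equiv), Et3N (2 equiv), DMAP (10 mol%), CH2Cl2, 0 °C to rt
Reagents that add atoms: 3-phenylpropanoyl chloride (21), O=C(Cl)CCc1ccccc1
Why: DMAP-catalysed acylation of the single free phenol, which has no free ortho hydroxyl to or from which an acyl group could migrate, should complete the mixed diester with no competition between the two para oxygens.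

Step 8
Reactants: 22 2,5-bis(benzyloxy)-3,6-bis[4-(benzyloxy)phenyl]-4-[(3-phenylpropanoyl)oxy]phenyl (S)-3-[(tert-butyldimethylsilyl)oxy]butanoate
Product: 23 2,5-bis(benzyloxy)-3,6-bis[4-(benzyloxy)phenyl]-4-[(3-phenylpropanoyl)oxy]phenyl (S)-3-hydroxybutanoate
Conditions: HF·pyridine, pyridine, THF, 0 °C to rt
Reagents that add atoms: none
Why: Buffered fluoride cleavage of the secondary silyl ether should leave aryl esters and benzyl ethers intact, and it is done while all four phenols are still benzylated, so that neither fluoride nor base meets an ester next to a free phenol.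

Step 9
Reactants: 23 2,5-bis(benzyloxy)-3,6-bis[4-(benzyloxy)phenyl]-4-[(3-phenylpropanoyl)oxy]phenyl (S)-3-hydroxybutanoate
Product: 24 2,5-dihydroxy-3,6-bis(4-hydroxyphenyl)-4-[(3-phenylpropanoyl)oxy]phenyl (S)-3-hydroxybutanoate (CNP0296884.1)
Conditions: H2 (1 atm), Pd(OH)2/C, THF/EtOAc 1:1, rt; filter under Ar, evaporate below 30 °C
Reagents that add atoms: none
Why: Heterogeneous catalytic hydrogenolysis of the four aryl benzyl ethers under neutral conditions should leave both aryl esters, the phenyl ring of the phenylpropanoate and the (S) carbinol untouched and supplies no base for ortho acyl migration.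

**Compound list**
1 | squaric acid (3,4-dihydroxycyclobut-3-ene-1,2-dione) | O=C1C(=O)C(O)=C1O | starting material
2 | benzyl alcohol | OCc1ccccc1 | starting material
3 | dibenzyl squarate (3,4-bis(benzyloxy)cyclobut-3-ene-1,2-dione) | O=C1C(=O)C(OCc2ccccc2)=C1OCc1ccccc1 | intermediate
4 | 1-(benzyloxy)-4-bromobenzene | Brc1ccc(OCc2ccccc2)cc1 | starting material
5 | [4-(benzyloxy)phenyl]lithium | [Li]c1ccc(OCc2ccccc2)cc1 | intermediate
6 | 2,3-bis(benzyloxy)-4-[4-(benzyloxy)phenyl]-4-hydroxycyclobut-2-en-1-one (racemic) | O=C1C(OCc2ccccc2)=C(OCc2ccccc2)C1(O)c1ccc(OCc2ccccc2)cc1 | intermediate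
7 | 3-(benzyloxy)-4-[4-(benzyloxy)phenyl]cyclobut-3-ene-1,2-dione | O=C1C(=O)C(OCc2ccccc2)=C1c1ccc(OCc2ccccc2)cc1 | intermediate
8 | 1-(benzyloxy)-4-ethynylbenzene | C#Cc1ccc(OCc2ccccc2)cc1 | starting material
9 | 1-(benzyloxy)-4-[2-(benzyloxy)ethenyl]benzene (E/Z mixture) | C(=COCc1ccccc1)c1ccc(OCc2ccccc2)cc1 | intermediate
10 | 1-(benzyloxy)-4-[2-(benzyloxy)-1,2-dibromoethyl]benzene (mixture of diastereomers) | BrC(c1ccc(OCc2ccccc2)cc1)C(Br)OCc1ccccc1 | intermediate
11 | 1-(benzyloxy)-4-[(Z)-2-(benzyloxy)-1-bromoethenyl]benzene | Br/C(c1ccc(OCc2ccccc2)cc1)=C\OCc1ccccc1 | intermediate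
12 | (S)-3-hydroxybutanoic acid | C[C@H](O)CC(=O)O | starting material
13 | tert-butyldimethylsilyl (S)-3-[(tert-butyldimethylsilyl)oxy]butanoate | C[C@H](O[Si](C)(C)C(C)(C)C)CC(=O)O[Si](C)(C)C(C)(C)C | intermediate
14 | (S)-3-[(tert-butyldimethylsilyl)oxy]butanoyl chloride | C[C@H](O[Si](C)(C)C(C)(C)C)CC(=O)Cl | intermediate
15 | {(E)-2-(benzyloxy)-1-[4-(benzyloxy)phenyl]ethenyl}lithium (lithium cis to the benzyloxy group, configuration of 11 retained) | [Li]/C(c1ccc(OCc2ccccc2)cc1)=C\OCc1ccccc1 | intermediate
16 | lithium 2-(benzyloxy)-1-{(Z)-2-(benzyloxy)-1-[4-(benzyloxy)phenyl]ethenyl}-3-[4-(benzyloxy)phenyl]-4-oxocyclobut-2-en-1-olate (racemic) | [Li+].[O-]C1(C(=O)C(c2ccc(OCc3ccccc3)cc2)=C1OCc1ccccc1)/C(c1ccc(OCc2ccccc2)cc1)=C\OCc1ccccc1 | intermediate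
17 | 2-(benzyloxy)-1-{(Z)-2-(benzyloxy)-1-[4-(benzyloxy)phenyl]ethenyl}-3-[4-(benzyloxy)phenyl]-4-oxocyclobut-2-en-1-yl (S)-3-[(tert-butyldimethylsilyl)oxy]butanoate (two diastereomers at the ring carbinol carbon) | C[C@H](O[Si](C)(C)C(C)(C)C)CC(=O)OC1(C(=O)C(c2ccc(OCc3ccccc3)cc2)=C1OCc1ccccc1)/C(c1ccc(OCc2ccccc2)cc1)=C\OCc1ccccc1 | intermediate
18 | (1Z,3Z)-1,4-bis(benzyloxy)-2,5-bis[4-(benzyloxy)phenyl]-6-oxohexa-1,3,5-trien-3-yl (S)-3-[(tert-butyldimethylsilyl)oxy]butanoate (dienylketene) | C[C@H](O[Si](C)(C)C(C)(C)C)CC(=O)O/C(=C(\OCc1ccccc1)C(=C=O)c1ccc(OCc2ccccc2)cc1)/C(c1ccc(OCc2ccccc2)cc1)=C\OCc1ccccc1 | intermediate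
19 | 3,6-bis(benzyloxy)-2,5-bis[4-(benzyloxy)phenyl]-4-oxocyclohexa-1,5-dien-1-yl (S)-3-[(tert-butyldimethylsilyl)oxy]butanoate (transient sp3 carbon at ring position 3, configuration not defined) | C[C@H](O[Si](C)(C)C(C)(C)C)CC(=O)OC1=C(c2ccc(OCc3ccccc3)cc2)C(OCc2ccccc2)C(=O)C(c2ccc(OCc3ccccc3)cc2)=C1OCc1ccccc1 | intermediate
20 | 2,5-bis(benzyloxy)-3,6-bis[4-(benzyloxy)phenyl]-4-hydroxyphenyl (S)-3-[(tert-butyldimethylsilyl)oxy]butanoate | C[C@H](O[Si](C)(C)C(C)(C)C)CC(=O)Oc1c(OCc2ccccc2)c(-c2ccc(OCc3ccccc3)cc2)c(O)c(OCc2ccccc2)c1-c1ccc(OCc2ccccc2)cc1 | intermediate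
21 | 3-phenylpropanoyl chloride | O=C(Cl)CCc1ccccc1 | starting material
22 | 2,5-bis(benzyloxy)-3,6-bis[4-(benzyloxy)phenyl]-4-[(3-phenylpropanoyl)oxy]phenyl (S)-3-[(tert-butyldimethylsilyl)oxy]butanoate | C[C@H](O[Si](C)(C)C(C)(C)C)CC(=O)Oc1c(OCc2ccccc2)c(-c2ccc(OCc3ccccc3)cc2)c(OC(=O)CCc2ccccc2)c(OCc2ccccc2)c1-c1ccc(OCc2ccccc2)cc1 | intermediate
23 | 2,5-bis(benzyloxy)-3,6-bis[4-(benzyloxy)phenyl]-4-[(3-phenylpropanoyl)oxy]phenyl (S)-3-hydroxybutanoate | C[C@H](O)CC(=O)Oc1c(OCc2ccccc2)c(-c2ccc(OCc3ccccc3)cc2)c(OC(=O)CCc2ccccc2)c(OCc2ccccc2)c1-c1ccc(OCc2ccccc2)cc1 | intermediate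
24 | 2,5-dihydroxy-3,6-bis(4-hydroxyphenyl)-4-[(3-phenylpropanoyl)oxy]phenyl (S)-3-hydroxybutanoate (CNP0296884.1) | C[C@H](O)CC(=O)Oc1c(O)c(-c2ccc(O)cc2)c(OC(=O)CCc2ccccc2)c(O)c1-c1ccc(O)cc1 | target

**Step count and risks**
Total steps: 9. Longest linear sequence: 6 (steps 1, 2, 6, 7, 8, 9).

Steps most likely to fail:

1. Step 6 (key step). The tertiary allylic ester 17 may ionise or undergo a 1,3-acyloxy shift before the ring opens, the acyloxy group may rotate inward, or acylation of the hindered alkoxide may stay incomplete. Closure onto the oxygen-bearing alkene terminus is also polarity-mismatched and may be slow. The fallback sets out from lithium alkoxide 16 and comes back at phenol 20. The alkoxide would be trapped with chlorotrimethylsilane to give 3-(benzyloxy)-4-{(Z)-2-(benzyloxy)-1-[4-(benzyloxy)phenyl]ethenyl}-2-[4-(benzyloxy)phenyl]-4-[(trimethylsilyl)oxy]cyclobut-2-en-1-one F1, the carbinol substituent for which this ring expansion is best established. Heating F1 in toluene should give 2,5-bis(benzyloxy)-3,6-bis[4-(benzyloxy)phenyl]-4-[(trimethylsilyl)oxy]phenol F2. Its free phenol would be acylated with 14 (Et3N, DMAP) to 2,5-bis(benzyloxy)-3,6-bis[4-(benzyloxy)phenyl]-4-[(trimethylsilyl)oxy]phenyl (S)-3-[(tert-butyldimethylsilyl)oxy]butanoate F3. Aqueous citric acid in THF should then remove only the aryl trimethylsilyl ether; because the core is symmetric, the product is 20. The acyl group thus enters after the ring is formed instead of before.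

2. Step 4. Bromine may attack the electron-rich arenes instead of the enol ether, elimination may give the (E)-bromide (whose lithium derivative would lose lithium benzyloxide), or the bromo enol ether may hydrolyse on silica. The fallback sets out from benzyl alcohol 2 and comes back at bromide 11, bypassing steps 3 and 4. Formylation with formic acid would give benzyl formate F4. Dibromoolefination of the formate carbonyl (CBr4, PPh3, Ramirez-type) would give 1,1-dibromo-2-(benzyloxy)ethene F5. Suzuki–Miyaura mono-coupling with 4-(benzyloxy)phenylboronic acid (Pd2(dba)3, tri(2-furyl)phosphine, aqueous Na2CO3, dioxane) should take place at the less hindered bromine trans to the benzyloxy group, which fixes the (Z) geometry of 11 by the order of bond formation, not by an elimination.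

3. Step 3. Addition of benzyloxide to the electron-rich alkyne may be sluggish, and the alkyne may oligomerise under the basic conditions. The fallback sets out from aryllithium 5 and comes back at enol ether 9. Formylation of 5 with DMF would give 4-(benzyloxy)benzaldehyde F6. Wittig olefination with the ylide from (benzyloxymethyl)triphenylphosphonium chloride and KOt-Bu in THF should give 9 as an E/Z mixture, which is acceptable because step 4 erases the geometry.

**Further compounds**
F1 | step 6 | 3-(benzyloxy)-4-{(Z)-2-(benzyloxy)-1-[4-(benzyloxy)phenyl]ethenyl}-2-[4-(benzyloxy)phenyl]-4-[(trimethylsilyl)oxy]cyclobut-2-en-1-one (racemic) | C[Si](C)(C)OC1(C(=O)C(c2ccc(OCc3ccccc3)cc2)=C1OCc1ccccc1)/C(c1ccc(OCc2ccccc2)cc1)=C\OCc1ccccc1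
F2 | step 6 | 2,5-bis(benzyloxy)-3,6-bis[4-(benzyloxy)phenyl]-4-[(trimethylsilyl)oxy]phenol | C[Si](C)(C)Oc1c(OCc2ccccc2)c(-c2ccc(OCc3ccccc3)cc2)c(O)c(OCc2ccccc2)c1-c1ccc(OCc2ccccc2)cc1
F3 | step 6 | 2,5-bis(benzyloxy)-3,6-bis[4-(benzyloxy)phenyl]-4-[(trimethylsilyl)oxy]phenyl (S)-3-[(tert-butyldimethylsilyl)oxy]butanoate | C[C@H](O[Si](C)(C)C(C)(C)C)CC(=O)Oc1c(OCc2ccccc2)c(-c2ccc(OCc3ccccc3)cc2)c(O[Si](C)(C)C)c(OCc2ccccc2)c1-c1ccc(OCc2ccccc2)cc1
F4 | step 4 | benzyl formate | O=COCc1ccccc1
F5 | step 4 | 1,1-dibromo-2-(benzyloxy)ethene | BrC(Br)=COCc1ccccc1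
F6 | step 3 | 4-(benzyloxy)benzaldehyde | O=Cc1ccc(OCc2ccccc2)cc1
A1 | direct plan | 2,5-bis(benzyloxy)-3,6-dibromo-1,4-benzoquinone | O=C1C(Br)=C(OCc2ccccc2)C(=O)C(Br)=C1OCc1ccccc1
A2 | direct plan | 2,5-bis(benzyloxy)-3,6-bis[4-(benzyloxy)phenyl]-1,4-benzoquinone | O=C1C(OCc2ccccc2)=C(c2ccc(OCc3ccccc3)cc2)C(=O)C(OCc2ccccc2)=C1c1ccc(OCc2ccccc2)cc1
A3 | direct plan | 2,5-bis(benzyloxy)-3,6-bis[4-(benzyloxy)phenyl]benzene-1,4-diol | Oc1c(OCc2ccccc2)c(-c2ccc(OCc3ccccc3)cc2)c(O)c(OCc2ccccc2)c1-c1ccc(OCc2ccccc2)cc1
A4 | direct plan | 2,5-bis(benzyloxy)-3,6-bis[4-(benzyloxy)phenyl]-4-hydroxyphenyl 3-phenylpropanoate | O=C(CCc1ccccc1)Oc1c(OCc2ccccc2)c(-c2ccc(OCc3ccccc3)cc2)c(O)c(OCc2ccccc2)c1-c1ccc(OCc2ccccc2)cc1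
A5 | direct plan | 2,5-bis(benzyloxy)-3,6-bis[4-(benzyloxy)phenyl]-4-[(3-phenylpropanoyl)oxy]phenyl (S)-3-(benzyloxy)butanoate | C[C@H](OCc1ccccc1)CC(=O)Oc1c(OCc2ccccc2)c(-c2ccc(OCc3ccccc3)cc2)c(OC(=O)CCc2ccccc2)c(OCc2ccccc2)c1-c1ccc(OCc2ccccc2)cc1
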